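The readings are calculated from invented constants, noise included.

Time is what we watch here: the flasks below are read at 25 h, and they differ in when their last addition went in.

| setting | birch | ash | south-east | north | west | north-east | east |
|---|---|---|---|---|---|---|---|
| starting complex | 0.20 M | 0.20 M | 0.20 M | 0.20 M (fed, over 15 h) | 0.20 M | 0.20 M (fed, over 1.5 h) | 0.20 M |
| incoming ligand | 0.19 M | 0.38 M | 0.190 M (in portions, 4, over 15 h) | 0.190 M | 0.190 M (fed, over 15 h) | 0.190 M | 0.190 M |
| leaving ligand | 1 M | 1 M | 1.00 M | 1.00 M | 1.00 M | 1.00 M | 1.00 M |
| remark | run made earlier | run made earlier | first portion at the start, last at 15 h | all else is in the flask from the start; the feed brings no volume worth counting | all else is in the flask from the start; the feed brings no volume worth counting | all else is in the flask from the start; the feed brings no volume worth counting | everything together at the start |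
| time |  |  | 25 h | 25 h | 25 h | 25 h | 25 h |

| run | time / h | complex with three exchanged / % | isomer of the product / % |
|---|---|---|---|
| birch | 2.00 | 0.5 | 0.3 |
| birch | 6.00 | 1.2 | 0.6 |
| birch | 12.0 | 0.3 | 0 |
| birch | 20.0 | 0 | 0.8 |
| birch | 25.0 | 0.1 | 0.1 |
| ash | 1.50 | 1.1 | 0 |
| ash | 3.00 | 2.4 | 0 |
| ash | 5.00 | 4.6 | 1.3 |
| ash | 6.00 | 4.8 | 0.4 |
| ash | 8.00 | 5.1 | 0.7 |

(each reading ± 0.5 percentage points)

1. the best flask by share of complex with three exchanged in complex with three exchanged plus isomer of the product; "all alike" if 1.5 percentage points covers them all (south-east / north / west / north-east / east / all alike)
2. share of complex with three exchanged in complex with three exchanged plus isomer of the product at the end, south-east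
3. share of complex with three exchanged in complex with three exchanged plus isomer of the product at the end, north
4. share of complex with three exchanged in complex with three exchanged plus isomer of the product at the end, west
5. share of complex with three exchanged in complex with three exchanged plus isomer of the product at the end, north-east
6. share of complex with three exchanged in complex with three exchanged plus isomer of the product at the end, east

- a reading or a percentage of complex with three exchanged counts all its forms, free or not

We follow the earlier runs in slow motion. In the first instants the ligands exchange one after the other on the starting complex, and at 1.50 h the ash run reads 1.1% of complex with three exchanged beside 0% of isomer. In the middle the product builds up and the isomer appears behind it, so at 8.00 h the ash run reads 5.1% and 0.7%, which makes the share of the product in the pair 87.9%, a reading that carries a scatter of 0.5 percentage points on each number. Towards the end we have the birch run, but its readings at 25.0 h, 0.1% of complex with three exchanged and 0.1% of isomer, both lie within the scatter of 0.5 points of nothing, so they give no share we can use.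

What we expect to matter at the reading is how long the mixture has been complete. For south-east, north and west that is 10.0 h, the standing time: the hours between the last addition and the reading. For north-east it is 23.5 h, and for east it is 25 h. The ash run lost 12.1% of the pair in 8.00 h, and a straight carry-over of that drift across the 15.0 h by which east outstands south-east gives a gap of 23 points, far above the margin of 1.5 points. We therefore reckon on kinetic rather than thermodynamic control of the share at the reading, with south-east, north and west above north-east and east.

The forecast says all alike, at 80% for each flask, on the ground that “the routes should be forgotten by 25 h”.

The flasks give 76.5% for south-east, 74.8% for west, 68.2% for north, 64.4% for north-east and 64.0% for east, so south-east is best. The gap between south-east and east is 12 points, less than our 23 points, and north lies 6.6 points below west at the same standing time.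

    starting complex + incoming ligand ⇌ leaving ligand + complex with one exchanged (K = 200, k = 1.50 M⁻¹ h⁻¹)
    complex with one exchanged + incoming ligand ⇌ leaving ligand + complex with two exchanged (K = 3.00, k = 1.50 M⁻¹ h⁻¹)
    complex with two exchanged + incoming ligand ⇌ leaving ligand + complex with three exchanged (K = 13.0, k = 0.380 M⁻¹ h⁻¹)
    complex with three exchanged ⇌ isomer of the product (K = 0.920, k = 0.0650 h⁻¹)
    starting complex + complex with three exchanged ⇌ idle adduct, settled at all times (K = 6.40 M⁻¹)
    complex with two exchanged → decomposed reagent (k = 0.0750 h⁻¹)

In east the standing time of 25 h is longer than the 11 h half-life of free complex with three exchanged by the forward step to the isomer alone, whereas south-east stands 10.0 h, shorter than that half-life of east. The same flask as south-east, read at 40 h, has stood 25.0 h, as long as east, and its share is 62.2%.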